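Ring B is not brought in as an arene but built on the chromone. Cutting C1'–C2' and C5'–C6' (after formal addition of two hydrogens) leads back to a C2-ethynyl chromone and 2,3-dimethoxybuta-1,3-diene. One thermal [4+2] cycloaddition closes the six-membered carbocycle and places both methoxy groups on the adjacent carbons C3' and C4', while the alkyne carbons become C1' and C6'; dehydrogenation then gives the veratryl ring. The cycloaddition substrate is 2-ethynyl-7-(prenyloxy)chromone with O3 masked as a benzoate, an ester that does not feed electron density into the dienophile and is later removed by mild base, which the prenyl ether tolerates.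

Key step: step 7

Remark: O3 is carried as a benzoate (installed in the chromone-forming step, cleaved last by methanolysis), so no acid is needed after the cycloaddition; the bonds formed and the carbon skeletons of the cycloaddition partners and of the adduct are unaffected by this choice.

Step 1
Reactants: 1 1-(2,4-dihydroxyphenyl)ethan-1-one; 2 1-bromo-3-methylbut-2-ene (prenyl bromide)
Product: 3 1-{2-hydroxy-4-[(3-methylbut-2-en-1-yl)oxy]phenyl}ethan-1-one
Conditions: K2CO3, acetone, reflux
Reagents that add atoms: none
Why: Williamson etherification is selective for the 4'-hydroxyl because the 2'-hydroxyl is held in a hydrogen bond to the ketone and is the weaker nucleophile under carbonate conditions.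

Step 2
Reactants: 3 1-{2-hydroxy-4-[(3-methylbut-2-en-1-yl)oxy]phenyl}ethan-1-one
Product: 4 (E)-3-(dimethylamino)-1-{2-hydroxy-4-[(3-methylbut-2-en-1-yl)oxy]phenyl}prop-2-en-1-one
Conditions: Me2NCH(OMe)2 (2 equiv), PhMe, 100 °C
Reagents that add atoms: N,N-dimethylformamide dimethyl acetal, COC(OC)N(C)C
Why: Condensation of the methyl ketone with the amide acetal (enaminone formation) is driven by loss of methanol and should give the E-enaminone with the ortho-hydroxyl left free for the coming ring closure.

Step 3
Reactants: 4 (E)-3-(dimethylamino)-1-{2-hydroxy-4-[(3-methylbut-2-en-1-yl)oxy]phenyl}prop-2-en-1-one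
Product: 6 7-[(3-methylbut-2-en-1-yl)oxy]-4-oxo-4H-chromen-3-yl benzoate, via α-benzoyloxy enaminone 5 (not isolated)
Conditions: (PhCO2)2 (2 equiv), ClCH2CH2Cl, 60 °C
Reagents that add atoms: dibenzoyl peroxide, O=C(OOC(=O)c1ccccc1)c1ccccc1
Why: Acyloxylative chromone annulation of an ortho-hydroxyaryl enaminone with an aroyl peroxide, in which the nucleophilic α-carbon is benzoyloxylated, the phenol closes 6-endo onto the amino-bearing carbon and dimethylamine is expelled, so that O3 arrives already protected while the isolated prenyl alkene is far less reactive toward the peroxide than the enaminone.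

Step 4
Reactants: 6 7-[(3-methylbut-2-en-1-yl)oxy]-4-oxo-4H-chromen-3-yl benzoate
Product: 8 2-iodo-7-[(3-methylbut-2-en-1-yl)oxy]-4-oxo-4H-chromen-3-yl benzoate, via chromon-2-ylzinc chloride 7 (not isolated)
Conditions: (2,2,6,6-tetramethylpiperidin-1-yl)zinc chloride–lithium chloride, TMPZnCl·LiCl (1.3 equiv), THF, 25 °C; then I2, 0 °C
Reagents that add atoms: iodine, II; (2,2,6,6-tetramethylpiperidin-1-yl)zinc chloride–lithium chloride, CC1(C)CCCC(C)(C)N1[Zn]Cl.[Li+].[Cl-], which puts ZnCl into intermediate 7 only
Why: Directed C–H zincation with a hindered zinc amide followed by iodinolysis should work because C2–H is the only vinylic and by far the most acidic C–H (flanked by O1 and the acyloxy-bearing C3, vinylogous to the C4 carbonyl), and the mild zinc base tolerates the benzoate and the enone and gives an organozinc that does not undergo acyl migration.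

Step 5
Reactants: 8 2-iodo-7-[(3-methylbut-2-en-1-yl)oxy]-4-oxo-4H-chromen-3-yl benzoate; 9 ethynyltrimethylsilane
Product: 10 7-[(3-methylbut-2-en-1-yl)oxy]-4-oxo-2-[(trimethylsilyl)ethynyl]-4H-chromen-3-yl benzoate
Conditions: PdCl2(PPh3)2 (3 mol%), CuI (5 mol%), Et3N, THF, rt
Reagents that add atoms: none
Why: Sonogashira coupling at the vinylogous acyl iodide C2–I is fast at room temperature, and the tertiary amine base can neither displace iodide by addition–elimination nor cleave the benzoate.

Step 6
Reactants: 10 7-[(3-methylbut-2-en-1-yl)oxy]-4-oxo-2-[(trimethylsilyl)ethynyl]-4H-chromen-3-yl benzoate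
Product: 11 2-ethynyl-7-[(3-methylbut-2-en-1-yl)oxy]-4-oxo-4H-chromen-3-yl benzoate
Conditions: Bu4NF, AcOH (1:1.2), THF, −20 to 0 °C
Reagents that add atoms: none
Why: Fluoride-induced protodesilylation under acetic acid buffering cleaves the alkynyl C–Si bond without producing alkoxide or unbuffered fluoride that could add to the activated enynone or attack the benzoate.

Step 7
Reactants: 11 2-ethynyl-7-[(3-methylbut-2-en-1-yl)oxy]-4-oxo-4H-chromen-3-yl benzoate; 12 2,3-dimethoxybuta-1,3-diene
Product: 13 2-(4,5-dimethoxycyclohexa-1,4-dien-1-yl)-7-[(3-methylbut-2-en-1-yl)oxy]-4-oxo-4H-chromen-3-yl benzoate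
Conditions: 12 (6 equiv), BHT (5 mol%), PhMe, sealed tube, 120 °C
Reagents that add atoms: none
Why: A concerted, thermally allowed [4π+2π] cycloaddition is expected, in which the HOMO of the s-cis bis-enol ether diene meets the LUMO of the terminal alkyne, lowered by conjugation through C2=C3 to the C4 carbonyl and not raised by an ether donor at O3 because that oxygen is acylated. The closest known reaction type is the Diels–Alder reaction of 2,3-dialkoxybutadienes with conjugated alkynes such as propiolates and ynones, which gives 4,5-dialkoxycyclohexa-1,4-dienes. The six-membered carbocycle of ring B is closed by intermolecular cycloaddition, both new bonds (C1'–C2' and C5'–C6') forming in the same step and the former alkyne remaining as the C1'=C6' double bond. No stereocentre is created. The step needs chemoselectivity among the π bonds and a thermal window: the diene is symmetric so no regiochemistry arises, the terminal alkyne is the only unhindered electron-poor 2π partner (C2=C3 is tetrasubstituted, the prenyl alkene is electron-rich and trisubstituted), and 120 °C lies well below the roughly 180 °C and above usually needed for Claisen rearrangement of aryl prenyl ethers. Excess diene and a radical inhibitor offset its slow self-condensation.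

Step 8
Reactants: 13 2-(4,5-dimethoxycyclohexa-1,4-dien-1-yl)-7-[(3-methylbut-2-en-1-yl)oxy]-4-oxo-4H-chromen-3-yl benzoate
Product: 14 2-(3,4-dimethoxyphenyl)-7-[(3-methylbut-2-en-1-yl)oxy]-4-oxo-4H-chromen-3-yl benzoate
Conditions: DDQ (1.05 equiv), dry PhMe, 0 °C to rt
Reagents that add atoms: none
Why: Dehydrogenation of a 1,4-cyclohexadiene by DDQ (hydride abstraction from a doubly allylic CH2, then proton loss) is driven by aromatisation to the veratryl ring and should be much faster than oxidation of the electron-poor aryl prenyl ether when one equivalent of oxidant is used without water.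

Step 9
Reactants: 14 2-(3,4-dimethoxyphenyl)-7-[(3-methylbut-2-en-1-yl)oxy]-4-oxo-4H-chromen-3-yl benzoate
Product: 15 2-(3,4-dimethoxyphenyl)-3-hydroxy-7-[(3-methylbut-2-en-1-yl)oxy]-4H-chromen-4-one
Conditions: K2CO3, MeOH–THF, N2, 0 °C to rt; then aq. NH4Cl
Reagents that add atoms: none
Why: Base-mediated transesterification (methanolysis) of the enol-type benzoate, an activated ester whose leaving group is the acidic flavonol oxygen, should free the 3-hydroxyl under conditions that leave the aryl prenyl ether and the methyl ethers untouched.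

Compound list
1 | 1-(2,4-dihydroxyphenyl)ethan-1-one (2',4'-dihydroxyacetophenone) | CC(=O)c1ccc(O)cc1O | starting material
2 | 1-bromo-3-methylbut-2-ene (prenyl bromide) | CC(C)=CCBr | starting material
3 | 1-{2-hydroxy-4-[(3-methylbut-2-en-1-yl)oxy]phenyl}ethan-1-one | CC(=O)c1ccc(OCC=C(C)C)cc1O | intermediate
4 | (E)-3-(dimethylamino)-1-{2-hydroxy-4-[(3-methylbut-2-en-1-yl)oxy]phenyl}prop-2-en-1-one | CN(C)/C=C/C(=O)c1ccc(OCC=C(C)C)cc1O | intermediate
5 | (Z)-3-(dimethylamino)-1-{2-hydroxy-4-[(3-methylbut-2-en-1-yl)oxy]phenyl}-1-oxoprop-2-en-2-yl benzoate (α-benzoyloxy enaminone, formed in the flask) | CN(C)/C=C(\OC(=O)c1ccccc1)C(=O)c1ccc(OCC=C(C)C)cc1O | intermediate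
6 | 7-[(3-methylbut-2-en-1-yl)oxy]-4-oxo-4H-chromen-3-yl benzoate | O=C(Oc1coc2cc(OCC=C(C)C)ccc2c1=O)c1ccccc1 | intermediate
7 | {3-(benzoyloxy)-7-[(3-methylbut-2-en-1-yl)oxy]-4-oxo-4H-chromen-2-yl}zinc chloride (chromon-2-ylzinc chloride, formed in the flask as its LiCl complex) | O=C(Oc1c([Zn]Cl)oc2cc(OCC=C(C)C)ccc2c1=O)c1ccccc1 | intermediate
8 | 2-iodo-7-[(3-methylbut-2-en-1-yl)oxy]-4-oxo-4H-chromen-3-yl benzoate | O=C(Oc1c(I)oc2cc(OCC=C(C)C)ccc2c1=O)c1ccccc1 | intermediate
9 | ethynyltrimethylsilane | C#C[Si](C)(C)C | starting material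
10 | 7-[(3-methylbut-2-en-1-yl)oxy]-4-oxo-2-[(trimethylsilyl)ethynyl]-4H-chromen-3-yl benzoate | C[Si](C)(C)C#Cc1oc2cc(OCC=C(C)C)ccc2c(=O)c1OC(=O)c1ccccc1 | intermediate
11 | 2-ethynyl-7-[(3-methylbut-2-en-1-yl)oxy]-4-oxo-4H-chromen-3-yl benzoate | C#Cc1oc2cc(OCC=C(C)C)ccc2c(=O)c1OC(=O)c1ccccc1 | intermediate
12 | 2,3-dimethoxybuta-1,3-diene | C=C(OC)C(=C)OC | starting material
13 | 2-(4,5-dimethoxycyclohexa-1,4-dien-1-yl)-7-[(3-methylbut-2-en-1-yl)oxy]-4-oxo-4H-chromen-3-yl benzoate | COC1=C(OC)CC(c2oc3cc(OCC=C(C)C)ccc3c(=O)c2OC(=O)c2ccccc2)=CC1 | intermediate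
14 | 2-(3,4-dimethoxyphenyl)-7-[(3-methylbut-2-en-1-yl)oxy]-4-oxo-4H-chromen-3-yl benzoate | COc1ccc(-c2oc3cc(OCC=C(C)C)ccc3c(=O)c2OC(=O)c2ccccc2)cc1OC | intermediate
15 | 2-(3,4-dimethoxyphenyl)-3-hydroxy-7-[(3-methylbut-2-en-1-yl)oxy]-4H-chromen-4-one | COc1ccc(-c2oc3cc(OCC=C(C)C)ccc3c(=O)c2O)cc1OC | target

Total steps: 9. Longest linear sequence: 9 steps (1 to 15).

Steps most likely to fail

Step 7. The cycloaddition may be too slow at temperatures that still avoid [3,3] rearrangement of the aryl prenyl ether, while the diene is lost to self-condensation. Fallback: ring B would be attached as a preformed arene instead of being built. Setting out from 8, Suzuki–Miyaura coupling with (3,4-dimethoxyphenyl)boronic acid (Pd(PPh3)4, anhydrous K3PO4, 1,4-dioxane, 80 °C) should give the protected flavonol directly and comes back to the route at 14; no new compound lies on this path.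

Step 4. Metalation may be incomplete, or the metalated species may suffer acyl transfer from O3 to C2 before iodine is added. Fallback: the iodine would be introduced by electrophilic substitution on the free enol instead of by metalation. Setting out from 6, the benzoate would be cleaved with K2CO3 in methanol to 3-hydroxy-7-[(3-methylbut-2-en-1-yl)oxy]-4H-chromen-4-one F1, which would be iodinated at C2 with iodine and Na2CO3 in aqueous THF at 0 °C (substitution at the enol carbon next to O1, the mode in which 3-hydroxy-4-pyranones are halogenated) to 3-hydroxy-2-iodo-7-[(3-methylbut-2-en-1-yl)oxy]-4H-chromen-4-one F2; benzoylation (PhCOCl, pyridine, CH2Cl2, 0 °C) comes back to the route at 8.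

Step 3. The peroxide may attack the prenyl double bond or the allylic ether position by radical pathways, or the ring may fail to close after acyloxylation. Fallback: the oxygen at C3 would be introduced by nucleophilic epoxidation of the preformed chromone. Setting out from 4, ring closure in acetic acid at 60 °C would give 7-[(3-methylbut-2-en-1-yl)oxy]-4H-chromen-4-one F3; Weitz–Scheffer epoxidation (H2O2, NaOH, CH2Cl2–MeOH, 0 °C), which spares the electron-rich prenyl alkene, would give racemic cis-fused 2,3-epoxy-7-[(3-methylbut-2-en-1-yl)oxy]chroman-4-one F4; catalytic pyridinium p-toluenesulfonate in CH2Cl2 would open the acetal-like epoxide to 3-hydroxy-7-[(3-methylbut-2-en-1-yl)oxy]-4H-chromen-4-one F1, and benzoylation (PhCOCl, pyridine) comes back to the route at 6.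

Further compounds
F0 | step 7 | none | none
F1 | step 4 | 3-hydroxy-7-[(3-methylbut-2-en-1-yl)oxy]-4H-chromen-4-one | CC(C)=CCOc1ccc2c(c1)occ(O)c2=O
F2 | step 4 | 3-hydroxy-2-iodo-7-[(3-methylbut-2-en-1-yl)oxy]-4H-chromen-4-one | CC(C)=CCOc1ccc2c(c1)oc(I)c(O)c2=O
F3 | step 3 | 7-[(3-methylbut-2-en-1-yl)oxy]-4H-chromen-4-one | CC(C)=CCOc1ccc2c(c1)occc2=O
F4 | step 3 | 2,3-epoxy-7-[(3-methylbut-2-en-1-yl)oxy]chroman-4-one (racemic, cis-fused; one enantiomer drawn) | O=C1c2ccc(OCC=C(C)C)cc2O[C@@H]2O[C@H]12
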